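The central O–C(=O) unit of the seven-membered dioxepinone is traced to carbon dioxide, with both of its bonds to the arenes cut. The key step exploits two features: the ring B carbon that carries the ester oxygen lies ortho to the formyl group and para to the lactone carbonyl, so a fluoride there is labile to SNAr, and the ring A carbon between the methyl group and the ether oxygen can carry boron. Copper-catalysed carboxylation of that aryl boronate with CO2 gives a carboxylate that displaces the fluoride in the same flask, closing the depsidone. The precursor is a fluorinated, boron-bearing diaryl ether whose lactol is locked as an (R)-1-phenylethyl acetal.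

Key step: step 10

Assumption: the lactol carbon of a 3-hydroxyphthalide epimerises through the open 2-formylbenzoic acid in protic or basic media, so its (S) configuration is fixed as a mixed acetal with (R)-1-phenylethanol (diastereomers separated in step 7) and is released only in the last step under neutral, aprotic conditions.

Step 1
Reactants: 1 3-fluoro-5-methylphenol
Product: 2 1-(benzyloxy)-3-fluoro-5-methylbenzene
Conditions: BnBr, K2CO3, DMF, rt
Reagents that add atoms: benzyl bromide (BrCc1ccccc1)
Why: Williamson etherification of the phenoxide should give the benzyl ether, which later directs the metalation and is removed by hydrogenolysis at the end.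

Step 2
Reactants: 2 1-(benzyloxy)-3-fluoro-5-methylbenzene
Product: 3 5-(benzyloxy)-2-bromo-1-fluoro-3-methylbenzene
Conditions: NBS, MeCN, 0 °C to rt, dark
Reagents that add atoms: N-bromosuccinimide (O=C1CCC(=O)N1Br)
Why: Electrophilic aromatic bromination with NBS in acetonitrile should occur para to the benzyloxy group, the strongest donor, at the carbon between F and CH3.

Step 3
Reactants: 3 5-(benzyloxy)-2-bromo-1-fluoro-3-methylbenzene
Product: 6 6-(benzyloxy)-3-bromo-2-fluoro-4-methylbenzaldehyde, via aryllithium 4 (not isolated), via lithium hemiaminal alkoxide 5 (not isolated)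
Conditions: LDA, THF, −78 °C; DMF, −78 °C; aq. HCl
Reagents that add atoms: N,N-dimethylformamide (CN(C)C=O)
Why: Directed ortho-metalation should remove the most acidic ring hydrogen, the one flanked by F and OBn and not adjacent to Br (so no halogen dance is expected), and formylation of the aryllithium with DMF gives the aldehyde after hydrolysis.

Step 4
Reactants: 7 4-fluoro-2-hydroxybenzoic acid
Product: 9 4-fluoro-2,5-dihydroxybenzoic acid, via aryl sulfate 8 (not isolated)
Conditions: K2S2O8, aq. NaOH, 0 °C to rt; then aq. HCl, 90 °C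
Reagents that add atoms: potassium persulfate ([K+].[K+].[O-]S(=O)(=O)OOS(=O)(=O)[O-])
Why: The Elbs persulfate oxidation of a phenolate is para-selective, so the oxygen should enter at the free carbon next to F, and acid hydrolysis of the aryl sulfate gives the hydroquinone.

Step 5
Reactants: 9 4-fluoro-2,5-dihydroxybenzoic acid
Product: 10 methyl 4-fluoro-2,5-dihydroxybenzoate
Conditions: MeOH, H2SO4 (cat.), reflux
Reagents that add atoms: methanol (CO)
Why: Fischer esterification masks the acid so that only the two phenols bind magnesium in the next step.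

Step 6
Reactants: 10 methyl 4-fluoro-2,5-dihydroxybenzoate
Product: 12 5-fluoro-6-formyl-3,4,7-trihydroxyisobenzofuran-1(3H)-one (racemic lactol), via diformyl ester 11 (not isolated)
Conditions: MgCl2, Et3N, (CH2O)n, MeCN, reflux; then aq. NaOH, rt, N2; then aq. HCl
Reagents that add atoms: formaldehyde as paraformaldehyde (C=O); sodium hydroxide ([Na+].[OH-])
Why: Magnesium phenoxide-directed ortho-formylation (Casnati–Skattebøl reaction) should formylate the only free ortho position of each phenol, which are the only two ring hydrogens, and saponification of the o-formyl ester, assisted by the neighbouring aldehyde, gives the acid, which closes to the lactol by ring–chain tautomerism.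

Step 7
Reactants: 12 5-fluoro-6-formyl-3,4,7-trihydroxyisobenzofuran-1(3H)-one; 13 (R)-1-phenylethanol
Product: 14 (3S)-5-fluoro-6-formyl-4,7-dihydroxy-3-[(1R)-1-phenylethoxy]isobenzofuran-1(3H)-one
Conditions: PPTS (cat.), toluene, 4 Å molecular sieves, 60 °C; separation of the C3 epimers by chromatography or crystallisation, the (3R) epimer being re-equilibrated under the same conditions
Reagents that add atoms: none
Why: Acid-catalysed pseudo-ester (mixed acetal) formation of a 3-hydroxyphthalide is reversible and should give both C3 epimers, which the (R)-auxiliary makes diastereomers, so the (3S) stereocenter is set by separation with recycling of the other epimer.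

Step 8
Reactants: 14 (3S)-5-fluoro-6-formyl-4,7-dihydroxy-3-[(1R)-1-phenylethoxy]isobenzofuran-1(3H)-one; 6 6-(benzyloxy)-3-bromo-2-fluoro-4-methylbenzaldehyde
Product: 16 (3S)-7-(benzyloxy)-4-[3-(benzyloxy)-6-bromo-2-formyl-5-methylphenoxy]-5-fluoro-6-formyl-3-[(1R)-1-phenylethoxy]isobenzofuran-1(3H)-one, via diaryl ether phenol 15 (not isolated)
Conditions: Cs2CO3, DMF, 80 °C; then BnBr, 50 °C
Reagents that add atoms: benzyl bromide (BrCc1ccccc1)
Why: SNAr of the fluoride ortho to the formyl group of 6 by the C4 phenoxide of 14 should give the diaryl ether, because the C7 phenoxide, flanked by formyl and lactone carbonyl, is a non-nucleophilic vinylogous carboxylate that also switches off the ring B fluoride, and Williamson benzylation of that phenoxide in the same flask switches the fluoride on again for step 10.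

Step 9
Reactants: 16 (3S)-7-(benzyloxy)-4-[3-(benzyloxy)-6-bromo-2-formyl-5-methylphenoxy]-5-fluoro-6-formyl-3-[(1R)-1-phenylethoxy]isobenzofuran-1(3H)-one
Product: 17 (3S)-7-(benzyloxy)-4-[3-(benzyloxy)-6-(5,5-dimethyl-1,3,2-dioxaborinan-2-yl)-2-formyl-5-methylphenoxy]-5-fluoro-6-formyl-3-[(1R)-1-phenylethoxy]isobenzofuran-1(3H)-one
Conditions: B2nep2, Pd2(dba)3 (cat.), XPhos, KOAc, 1,4-dioxane, 90 °C
Reagents that add atoms: bis(neopentyl glycolato)diboron (CC1(C)COB(OC1)B1OCC(C)(C)CO1)
Why: In this Miyaura borylation, zerovalent palladium with the bulky, electron-rich XPhos ligand should insert into the hindered C–Br bond and acetate-assisted transmetalation delivers the boronate, while aldehydes, the aryl fluoride, the benzyl ethers and the acetal are compatible with the weak, poorly soluble base.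

Step 10
Reactants: 17 (3S)-7-(benzyloxy)-4-[3-(benzyloxy)-6-(5,5-dimethyl-1,3,2-dioxaborinan-2-yl)-2-formyl-5-methylphenoxy]-5-fluoro-6-formyl-3-[(1R)-1-phenylethoxy]isobenzofuran-1(3H)-one
Product: 19 (1S)-4,10-bis(benzyloxy)-8-methyl-3,7-dioxo-1-[(1R)-1-phenylethoxy]-1,3-dihydro-7H-isobenzofuro[4,5-b][1,4]benzodioxepine-5,11-dicarbaldehyde, via caesium carboxylate 18 (not isolated)
Conditions: CO2 (1 atm), (IPr)CuCl (10 mol%; IPr = 1,3-bis(2,6-diisopropylphenyl)imidazol-2-ylidene), CsF, 4 Å molecular sieves, DMF, 90 °C
Reagents that add atoms: carbon dioxide (O=C=O)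
Why: Fluoride-assisted transmetalation of the boronate to the monovalent copper–carbene complex gives an aryl–copper species at the ring A carbon between CH3 and the ether oxygen, which inserts CO2 to form the aryl–C(=O) bond and releases caesium carboxylate 18, whose oxygen then attacks the fluorine-bearing ring B carbon by addition–elimination (SNAr) to form the O–aryl bond, the expelled fluoride returning to activate boron. The closest known reaction types are the copper–NHC-catalysed carboxylation of aryl boronic esters with CO2, a reaction type compatible with aldehydes under a CO2 atmosphere, and the SNAr lactonisation of carboxylates onto activated fluoroarenes. The seven-membered 1,4-dioxepinone ring closes in a 7-exo-trig mode through a Meisenheimer intermediate. No stereocenter is formed, and the acetal carbon set in step 7 should stay untouched because no acid is present and CO2 buffers the basicity of fluoride. The step needs attack at the C–F carbon and not at the ipso carbon of the diaryl ether (the six-membered Smiles pathway), which is secured because only the C–F carbon has the formyl group ortho and the lactone carbonyl para. The benzyl ether on the ring B phenol keeps these acceptors active, and the twisted, di-ortho-substituted carboxylate is held over ring B by the ether bridge.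

Step 11
Reactants: 19 (1S)-4,10-bis(benzyloxy)-8-methyl-3,7-dioxo-1-[(1R)-1-phenylethoxy]-1,3-dihydro-7H-isobenzofuro[4,5-b][1,4]benzodioxepine-5,11-dicarbaldehyde
Product: 20 (1S)-1,4,10-trihydroxy-8-methyl-3,7-dioxo-1,3-dihydro-7H-isobenzofuro[4,5-b][1,4]benzodioxepine-5,11-dicarbaldehyde (CNP0296574.1)
Conditions: H2 (1 atm), Pd/C, EtOAc, 0 °C to rt; filtration and evaporation at low temperature, no chromatography
Reagents that add atoms: none
Why: Hydrogenolysis over palladium on carbon should cleave the three benzylic C–O bonds on the side of the PhCH2 and PhCH(CH3) carbons, so the lactol C–O bond is not broken and the (S) configuration set in step 7 is retained under neutral, aprotic conditions.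

Compound list
1 | 3-fluoro-5-methylphenol | Cc1cc(O)cc(F)c1 | starting material
2 | 1-(benzyloxy)-3-fluoro-5-methylbenzene | Cc1cc(F)cc(OCc2ccccc2)c1 | intermediate
3 | 5-(benzyloxy)-2-bromo-1-fluoro-3-methylbenzene | Cc1cc(OCc2ccccc2)cc(F)c1Br | intermediate
4 | [2-(benzyloxy)-5-bromo-6-fluoro-4-methylphenyl]lithium | Cc1cc(OCc2ccccc2)c([Li])c(F)c1Br | intermediate
5 | lithium [2-(benzyloxy)-5-bromo-6-fluoro-4-methylphenyl](dimethylamino)methanolate | Cc1cc(OCc2ccccc2)c(C(O[Li])N(C)C)c(F)c1Br | intermediate
6 | 6-(benzyloxy)-3-bromo-2-fluoro-4-methylbenzaldehyde | Cc1cc(OCc2ccccc2)c(C=O)c(F)c1Br | intermediate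
7 | 4-fluoro-2-hydroxybenzoic acid | O=C(O)c1ccc(F)cc1O | starting material
8 | 4-fluoro-2-hydroxy-5-(sulfooxy)benzoic acid (present as its salt) | O=C(O)c1cc(OS(=O)(=O)O)c(F)cc1O | intermediate
9 | 4-fluoro-2,5-dihydroxybenzoic acid | O=C(O)c1cc(O)c(F)cc1O | intermediate
10 | methyl 4-fluoro-2,5-dihydroxybenzoate | COC(=O)c1cc(O)c(F)cc1O | intermediate
11 | methyl 4-fluoro-3,6-diformyl-2,5-dihydroxybenzoate | COC(=O)c1c(C=O)c(O)c(F)c(C=O)c1O | intermediate
12 | 5-fluoro-6-formyl-3,4,7-trihydroxyisobenzofuran-1(3H)-one (racemic lactol) | O=Cc1c(F)c(O)c2C(O)OC(=O)c2c1O | intermediate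
13 | (R)-1-phenylethanol | C[C@@H](O)c1ccccc1 | starting material
14 | (3S)-5-fluoro-6-formyl-4,7-dihydroxy-3-[(1R)-1-phenylethoxy]isobenzofuran-1(3H)-one | O=Cc1c(F)c(O)c2[C@@H](O[C@H](C)c3ccccc3)OC(=O)c2c1O | intermediate
15 | (3S)-4-[3-(benzyloxy)-6-bromo-2-formyl-5-methylphenoxy]-5-fluoro-6-formyl-7-hydroxy-3-[(1R)-1-phenylethoxy]isobenzofuran-1(3H)-one | Cc1cc(OCc2ccccc2)c(C=O)c(Oc2c(F)c(C=O)c(O)c3c2[C@@H](O[C@H](C)c2ccccc2)OC3=O)c1Br | intermediate
16 | (3S)-7-(benzyloxy)-4-[3-(benzyloxy)-6-bromo-2-formyl-5-methylphenoxy]-5-fluoro-6-formyl-3-[(1R)-1-phenylethoxy]isobenzofuran-1(3H)-one | Cc1cc(OCc2ccccc2)c(C=O)c(Oc2c(F)c(C=O)c(OCc3ccccc3)c3c2[C@@H](O[C@H](C)c2ccccc2)OC3=O)c1Br | intermediate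
17 | (3S)-7-(benzyloxy)-4-[3-(benzyloxy)-6-(5,5-dimethyl-1,3,2-dioxaborinan-2-yl)-2-formyl-5-methylphenoxy]-5-fluoro-6-formyl-3-[(1R)-1-phenylethoxy]isobenzofuran-1(3H)-one | Cc1cc(OCc2ccccc2)c(C=O)c(Oc2c(F)c(C=O)c(OCc3ccccc3)c3c2[C@@H](O[C@H](C)c2ccccc2)OC3=O)c1B1OCC(C)(C)CO1 | intermediate
18 | caesium 4-(benzyloxy)-2-{[(3S)-7-(benzyloxy)-5-fluoro-6-formyl-1-oxo-3-[(1R)-1-phenylethoxy]-1,3-dihydroisobenzofuran-4-yl]oxy}-3-formyl-6-methylbenzoate | Cc1cc(OCc2ccccc2)c(C=O)c(Oc2c(F)c(C=O)c(OCc3ccccc3)c3c2[C@@H](O[C@H](C)c2ccccc2)OC3=O)c1C(=O)[O-].[Cs+] | intermediate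
19 | (1S)-4,10-bis(benzyloxy)-8-methyl-3,7-dioxo-1-[(1R)-1-phenylethoxy]-1,3-dihydro-7H-isobenzofuro[4,5-b][1,4]benzodioxepine-5,11-dicarbaldehyde | Cc1cc(OCc2ccccc2)c(C=O)c2c1C(=O)Oc1c(C=O)c(OCc3ccccc3)c3c(c1O2)[C@@H](O[C@H](C)c1ccccc1)OC3=O | intermediate
20 | (1S)-1,4,10-trihydroxy-8-methyl-3,7-dioxo-1,3-dihydro-7H-isobenzofuro[4,5-b][1,4]benzodioxepine-5,11-dicarbaldehyde (CNP0296574.1) | Cc1cc(O)c(C=O)c2c1C(=O)Oc1c(C=O)c(O)c3c(c1O2)[C@@H](O)OC3=O | target

Total step count: 11. Longest linear sequence: 8 steps (steps 4 to 11, from 7 to 20).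

Steps most likely to fail

Step 10. Boron-to-copper transmetalation at the di-ortho-substituted boronate may be slow, so that protodeboronation outruns carboxylation, or the carboxylate may close the ring sluggishly. The fallback sets out from bromide 16, bypasses 17 and returns at 19. Palladium-catalysed hydroxycarbonylation (Pd(OAc)2, Xantphos, CO 1 atm, H2O, Et3N, DMF, 80 °C) should give 4-(benzyloxy)-2-{[(3S)-7-(benzyloxy)-5-fluoro-6-formyl-1-oxo-3-[(1R)-1-phenylethoxy]-1,3-dihydroisobenzofuran-4-yl]oxy}-3-formyl-6-methylbenzoic acid F1. Its caesium salt (Cs2CO3, DMF, 80 °C) should then close the lactone by the same SNAr to give 19.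

Step 8. Formation of the tetra-ortho-substituted diaryl ether may stall for steric reasons, since the fluoride of 6 is flanked by CHO and Br and the phenoxide by F and the acetal carbon. The fallback introduces bromine after the ether bond; it sets out from 2 (with 14) and returns at 16. Ortho-lithiation of 2 (LDA, THF, −78 °C) gives [2-(benzyloxy)-6-fluoro-4-methylphenyl]lithium F2, which adds to DMF to give lithium [2-(benzyloxy)-6-fluoro-4-methylphenyl](dimethylamino)methanolate F3, hydrolysed to 2-(benzyloxy)-6-fluoro-4-methylbenzaldehyde F4, whose fluoride has only one large ortho neighbour. SNAr with 14 (Cs2CO3, DMF) should give (3S)-4-[3-(benzyloxy)-2-formyl-5-methylphenoxy]-5-fluoro-6-formyl-7-hydroxy-3-[(1R)-1-phenylethoxy]isobenzofuran-1(3H)-one F5, benzylated in the same flask to (3S)-7-(benzyloxy)-4-[3-(benzyloxy)-2-formyl-5-methylphenoxy]-5-fluoro-6-formyl-3-[(1R)-1-phenylethoxy]isobenzofuran-1(3H)-one F6. Bromination with NBS (DMF, rt) should then occur on ring A para to its benzyloxy group, ring B having no C–H bond, to give 16.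

Step 11. The two formyl groups may be over-reduced, the benzylic lactol C–O bond may be hydrogenolysed, or the freed lactol may epimerise on prolonged contact with the catalyst. The fallback is a non-reductive cleavage that sets out from 19 and ends at 20. With BCl3 and pentamethylbenzene (CH2Cl2, −78 °C), the benzyl and 1-phenylethyl groups should leave as cations from their benzylic carbons and be trapped by the scavenger. The lactol C–O bond stays intact, and a cold, buffered aqueous work-up should give 20 directly without a new isolated compound.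

Further compounds
F1 | step 10 | 4-(benzyloxy)-2-{[(3S)-7-(benzyloxy)-5-fluoro-6-formyl-1-oxo-3-[(1R)-1-phenylethoxy]-1,3-dihydroisobenzofuran-4-yl]oxy}-3-formyl-6-methylbenzoic acid | Cc1cc(OCc2ccccc2)c(C=O)c(Oc2c(F)c(C=O)c(OCc3ccccc3)c3c2[C@@H](O[C@H](C)c2ccccc2)OC3=O)c1C(=O)O
F2 | step 8 | [2-(benzyloxy)-6-fluoro-4-methylphenyl]lithium | Cc1cc(F)c([Li])c(OCc2ccccc2)c1
F3 | step 8 | lithium [2-(benzyloxy)-6-fluoro-4-methylphenyl](dimethylamino)methanolate | Cc1cc(F)c(C(O[Li])N(C)C)c(OCc2ccccc2)c1
F4 | step 8 | 2-(benzyloxy)-6-fluoro-4-methylbenzaldehyde | Cc1cc(F)c(C=O)c(OCc2ccccc2)c1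
F5 | step 8 | (3S)-4-[3-(benzyloxy)-2-formyl-5-methylphenoxy]-5-fluoro-6-formyl-7-hydroxy-3-[(1R)-1-phenylethoxy]isobenzofuran-1(3H)-one | Cc1cc(OCc2ccccc2)c(C=O)c(Oc2c(F)c(C=O)c(O)c3c2[C@@H](O[C@H](C)c2ccccc2)OC3=O)c1
F6 | step 8 | (3S)-7-(benzyloxy)-4-[3-(benzyloxy)-2-formyl-5-methylphenoxy]-5-fluoro-6-formyl-3-[(1R)-1-phenylethoxy]isobenzofuran-1(3H)-one | Cc1cc(OCc2ccccc2)c(C=O)c(Oc2c(F)c(C=O)c(OCc3ccccc3)c3c2[C@@H](O[C@H](C)c2ccccc2)OC3=O)c1
F0 | step 11 | none | none
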